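## Retrosynthetic overview
1. Remove the three C5 units in reverse order of installation: the D-ring pyran (C7/O8, from prenal), the C10 prenyl, then the A-ring pyran (C2/O3, from prenal). This leaves (6aR,11aR)-3,8,9-trihydroxypterocarpan.
2. Cut C11a–O11 (ring C). The pterocarpan triol is an isomer of an isoflavan-2′,5′-quinone, and visible light drives the internal redox closure. C6a dictates C11a.
3. The quinone comes from (3R)-7,2′,4′,5′-tetramethoxyisoflavan by global demethylation and autoxidation.
4. Cut C4–C4a and C3–aryl (ring B). The isoflavan comes from an acyclic (R)-1-aryl-3-aryloxypropan-2-ol by an invertive phenonium 1,2-aryl shift with Friedel–Crafts closure.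
5. The alcohol comes from an aryl Grignard, (R)-epichlorohydrin (the only stereocentre source) and 3-methoxyphenol. Rings form in the order B, C, A-pyran, D-pyran.

Assumption: the SMILES decodes to the cis-(6aR,11aR) pterocarpan, the same series as (−)-medicarpin. Pterocarpan numbering is used throughout.

## Route

**Step 1**
Reactants: 1 (1-bromo-2,4,5-trimethoxybenzene); 2 ((R)-epichlorohydrin)
Product: 3, (2R)-1-chloro-3-(2,4,5-trimethoxyphenyl)propan-2-ol
Conditions: 1, Mg, THF; then CuI (10 mol %), 2, THF, −40 → 0 °C; aq NH4Cl
Reagents that add atoms: (R)-epichlorohydrin (reactant 2), ClC[C@H]1CO1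
Why: Cu-catalysed aryl-Grignard opening of a terminal epoxide occurs by SN2 at the ring CH2 faster than at C–Cl, so the bought C–O stereocentre is untouched and stays R.

**Step 2**
Reactants: 3; 4 (3-methoxyphenol)
Product: 5, (2R)-1-(3-methoxyphenoxy)-3-(2,4,5-trimethoxyphenyl)propan-2-ol
Conditions: K2CO3 (2.5 equiv), MeCN, 80 °C
Reagents that add atoms: 3-methoxyphenol (reactant 4), COc1cccc(O)c1
Why: Base closes the chlorohydrin to the epoxide (Williamson) and the phenoxide opens it at the terminal carbon (aryloxypropanol synthesis), and neither event touches the carbinol centre.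

**Step 3**
Reactants: 5
Product: 6, (3R)-7-methoxy-3-(2,4,5-trimethoxyphenyl)chroman, i.e. (3R)-7,2′,4′,5′-tetramethoxyisoflavan
Conditions: Tf2O (1.1 equiv), 2,6-di-tert-butyl-4-methylpyridine (1.5 equiv), CH2Cl2 (0.02 M), −78 °C; then HFIP (10 vol %), −78 → 0 °C
Reagents that add atoms: none
Why: Proposed new method: stereoinvertive phenonium-relay Friedel–Crafts cyclisation, in which the secondary triflate leaves with Ar1-3 assistance from the 2,4,5-trimethoxyphenyl ring attacking from the back (clean inversion, so the bought C–O centre becomes the 3R C–aryl centre), and the strongly stabilised, hence SN2-like, spiro-phenonium ion is opened at its unsubstituted CH2 by the tethered aryloxy ring para to OMe (six-ring Friedel–Crafts closure beats five-ring closure at the hindered, β-oxygen-deactivated CH), giving a net 1,2-aryl shift plus ring B; the closest known reaction types are phenonium 1,2-aryl migrations in solvolysis or deoxyfluorination of β-aryl alcohols and epoxy-arene cyclisation of aryl glycidyl ethers to chroman-3-ols.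

**Step 4**
Reactants: 6
Product: 7, 2-hydroxy-5-[(3R)-7-hydroxychroman-3-yl]-1,4-benzoquinone, i.e. (3R)-7,4′-dihydroxyisoflavan-2′,5′-quinone
Conditions: BBr3 (8 equiv), CH2Cl2, −78 °C → rt; MeOH quench; then air, EtOAc/pH 7 phosphate buffer, rt
Reagents that add atoms: none
Why: BBr3 cleaves the aryl methyl ethers faster than the chroman ether, and the freed 1,2,4-trihydroxyarene autoxidises to the 2-hydroxy-1,4-quinone while the resorcinol-type A ring is inert; neutral pH avoids quinone-methide tautomerisation at C3.

**Step 5**
Reactants: 7
Product: 8, (6aR,11aR)-3,8,9-trihydroxypterocarpan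
Conditions: hν (427 nm LEDs), degassed MeCN (5 mM), N2, 20 °C
Reagents that add atoms: none
Why: Proposed new method: redox-neutral photoisomerisation of an isoflavan-2′,5′-quinone to a pterocarpan, in which the excited quinone (n,π*/charge transfer from the electron-rich A ring) uses its C2′ carbonyl oxygen to remove the activated benzylic H-4 through a six-membered 1,5-HAT (or ET/PT) transition state, the radical pair collapses to the 7-hydroxy p-quinone methide plus hydroquinone, and the new 2′-OH adds to C4 on the only face it can reach, so the C3 (= C6a) centre enforces the cis-fused 11aR centre because a trans 6/5 fusion is too strained; the closest known reaction types are photocyclisation of alkyl-1,4-benzoquinones to 2,3-dihydrobenzofuran-5-ols via γ-H abstraction and the ground-state DDQ cyclisation of 2′-hydroxyisoflavans.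

**Step 6**
Reactants: 8; 9 (3-methylbut-2-enal, prenal)
Product: 10, (6aR,11aR)-8,9-dihydroxypterocarpan carrying a linear 2,2-dimethyl-2H-pyran on ring A (pyran O on C3, vinyl CH on C2)
Conditions: 9 (1.3 equiv), PhB(OH)2 (2.5 equiv), AcOH, toluene, reflux (Dean–Stark), N2; pinacol work-up
Reagents that add atoms: prenal, CC(C)=CC=O
Why: In this boronic-acid-templated chromenylation (ortho-hydroxyalkylation, benzodioxaborin, o-quinone methide, oxa-6π), one equivalent of PhB(OH)2 masks the 8,9-catechol as its cyclic boronate and the rest delivers prenal to the less hindered ortho carbon C2 (para to O5) of the only free phenol; no stereocentre is involved.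

**Step 7**
Reactants: 10; 11 (3-methylbut-2-en-1-ol, prenol)
Product: 12, the 10-(3-methylbut-2-enyl) derivative of 10 (6aR,11aR)
Conditions: 11 (1.5 equiv), acidic Al2O3, 1,2-dichloroethane, 80 °C, N2
Reagents that add atoms: prenol, CC(C)=CCO
Why: In this alumina-templated ortho-selective Friedel–Crafts allylation of a phenol, C10 (ortho to 9-OH and to O11) is the most nucleophilic free carbon, C7 has only one activating oxygen and is hindered, and ring A no longer has a free OH.

**Step 8**
Reactants: 12; 9 (prenal)
Product: 13, Lespecyrtin E4
Conditions: 9 (3 equiv), pyridine, 120 °C (sealed tube), N2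
Reagents that add atoms: prenal, CC(C)=CC=O
Why: In this pyridine-mediated phenol–enal chromenylation (ortho condensation, o-quinone methide, oxa-6π; precedented on hydroquinone-type phenols), C7 is the only free D-ring carbon and is ortho only to 8-OH, so the pyran can only close C7/O8 and 9-OH stays free; the basic medium spares the o-prenylphenol, both chromenes and both stereocentres.

## Compound list
1 | 1-bromo-2,4,5-trimethoxybenzene | COc1cc(OC)c(OC)cc1Br | starting material
2 | (R)-epichlorohydrin | ClC[C@H]1CO1 | starting material
3 | (2R)-1-chloro-3-(2,4,5-trimethoxyphenyl)propan-2-ol | ClC[C@H](O)Cc1cc(OC)c(OC)cc1OC | intermediate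
4 | 3-methoxyphenol | COc1cccc(O)c1 | starting material
5 | (2R)-1-(3-methoxyphenoxy)-3-(2,4,5-trimethoxyphenyl)propan-2-ol | COc1cccc(OC[C@H](O)Cc2cc(OC)c(OC)cc2OC)c1 | intermediate
6 | (3R)-7,2′,4′,5′-tetramethoxyisoflavan | COc1ccc2c(c1)OC[C@H](C2)c1cc(OC)c(OC)cc1OC | intermediate
7 | (3R)-7,4′-dihydroxyisoflavan-2′,5′-quinone | Oc1ccc2c(c1)OC[C@H](C2)C1=CC(=O)C(O)=CC1=O | intermediate
8 | (6aR,11aR)-3,8,9-trihydroxypterocarpan | Oc1cc2c(cc1O)O[C@H]1c3ccc(O)cc3OC[C@@H]21 | intermediate
9 | 3-methylbut-2-enal | CC(C)=CC=O | starting material
10 | A-ring dimethylpyrano-8,9-dihydroxypterocarpan (6aR,11aR) | Oc1cc2c(cc1O)O[C@H]1c3cc4c(cc3OC[C@@H]21)OC(C)(C)C=C4 | intermediate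
11 | 3-methylbut-2-en-1-ol | CC(C)=CCO | starting material
12 | 10-prenyl derivative of 10 (6aR,11aR) | Oc1cc2c(c(CC=C(C)C)c1O)O[C@H]1c3cc4c(cc3OC[C@@H]21)OC(C)(C)C=C4 | intermediate
13 | Lespecyrtin E4 | CC(C)=CCc1c(O)c2c(c3c1O[C@H]1c4cc5c(cc4OC[C@@H]31)OC(C)(C)C=C5)C=CC(C)(C)O2 | target

## Step count and risks
Total steps: 8. Longest linear sequence: 8.

The three steps most likely to fail:

1. **Step 5 (new photoisomerisation).**
   - Risks: unproductive back electron transfer, H-abstraction at C2–H (next to O), or loss of H-3 from the quinone methide to give the isoflav-3-ene.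
   - Fallback (known chemistry, ground state, external oxidant): reduce 7 with Na2S2O4 to the tetraol and tie the 4′,5′-catechol up as its cyclic carbonate to make the D ring electron-poor. Then close with stoichiometric DDQ, the established 2′-hydroxyisoflavan to pterocarpan cyclisation. K2CO3/MeOH then gives 8.

2. **Step 3 (new phenonium-relay cyclisation).**
   - Risks: ortho-OMe (MeO-5) participation giving a 2-(aryloxymethyl)dihydrobenzofuran, E1 loss to the cinnamyl ether, or five-ring closure.
   - Fallback (known chemistry, still from a bought stereocentre): build ArCO–CH(OMs)–CH2OAr′ from a glycidate or glycerate ester. Apply the established invertive 1,2-aryl migration of its dimethyl ketal to the 2-aryl-3-aryloxypropanoate. Then carry out Friedel–Crafts acylation to the isoflavanone and Et3SiH/TFA ionic reduction to 6.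

3. **Step 8 (chromenylation at hindered, singly activated C7 of an air-sensitive catechol).**
   - Risks: low reactivity at C7 and oxidation of the catechol.
   - Fallback: switch to an intramolecular sigmatropic route. Carry out Cu-catalysed O-alkylation of the less hindered 8-OH (9-OH is shielded by the prenyl) with 2-methylbut-3-yn-2-yl carbonate. Then heat (xylene, 140 °C) to trigger the aryl propargyl ether Claisen, [1,5]-H shift and oxa-6π sequence.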